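By the main step by itself, with the nucleophile held as charged, grey's electrophile has a half-life of 7.0 min, short against the 80 min of the run, so in a one-step world time is no question.

- grey: electrophile 17 mM; nucleophile 34.0 mM; time 80 min
- green: electrophile 17 mM; nucleophile 44.0 mM; time 80 min

    electrophile + nucleophile → acid set free + target (k1 = 2.9 M⁻¹ min⁻¹)
    nucleophile + acid set free ⇌ protonated nucleophile, settled at all times (K2 = 1900 M⁻¹)
    crystals ⇌ target, rate k3*(cs3 - [target]) while solid is left; crystals form when [target] > cs3 (cs3 = 8.2 mM, k3 = 1.4 min⁻¹)
    2 nucleophile → self-condensation product (k4 = 0.41 M⁻¹ min⁻¹)
    target ⇌ isomer of the product (K5 = 0.21, k5 = 0.013 min⁻¹)

- what is said of target includes crystals
- a doubled species enters its step squared and goes two at a time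
- crystals is a solid; its amount is given per volume of the solution
- run time (grey): 80 min

- part of the electrophile that has reacted at the end, grey
- part of the electrophile that has reacted at the end, green
- what raising the concentration of nucleophile from its lowest to its highest value here does to the part of the electrophile that has reacted (changes below 5 percentage points count as none) (it rises / it falls / no change)

I therefore counted nucleophile instead of time. Each turn of the main step costs two nucleophile, one to react and one to take the acid set free, because the binding constant times the charged nucleophile is 65, far above one. Grey charges 2.00 nucleophile per electrophile, just the price of full conversion, so I needed to compute only the correction for self-condensation. With σ = 0.141, the ratio of the self-condensation constant to the main one (a selectivity factor), each electrophile that goes is accompanied by σ times the ratio of free nucleophile to electrophile in self-condensation turns, each costing two nucleophile.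

My first way held that ratio at two, which gave a conversion of 78.0% for grey. My second way let the ratio move. With m = 0.717, the electrophile fraction left at zero free nucleophile, raised to the power m, equals one minus m times half the charged ratio. This gave 82.8% for grey, and this number, the part of the electrophile reacted when free nucleophile reaches zero with each acid bound, I call the stall conversion X.

The two ways parted by 4.8 percentage points, the first being lower. The first way cheats: self-condensation pulls the ratio below two, yet it goes on charging the side path at two. I kept X, which is 97.5% for green. I took X as the place where a run slows, so I expected grey near its X, green somewhat under its own, and a rise.

The forecast gave 81% for grey and 91% for green, and said it rises, on the ground that “Each conversion uses up two nucleophiles, one to react and one tied up by the released acid”. Its green stands 6.5 points below my X.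

The simulation gave 81.7% for grey and 90.6% for green: it rises, by 8.9 points. Grey stood just under its X, but neither flask had come to rest. The nucleophile balance moves X by free acid minus free nucleophile, over twice the electrophile charged. In a further flask like grey but with 14 mM of nucleophile, X is 38.6%; its 3.33 mM of free acid and 0.710 mM of free nucleophile lift that to 46.3%, and that flask reads 46.0%. Ten times the time still added 9.2 points in green, reaching 99.8%, and 16 points in grey, reaching 97.9%, past its X.

The rate constants were set for the occasion, and the outcome is calculated.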